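**Retrosynthetic overview**

- The target comes from its 3'-O-benzyl ether by hydrogenolysis, and the benzyl flavone from a 2-hydroxyaryl ynone by amine-mediated 6-endo O1–C2 closure (ring C, formed last).
- Ring A is not bought but built: C8a (O), C8 (OMe) and C7 (OMe) are three adjacent oxygen-bearing ring carbons, and they correspond to the C=O and the two methoxy-substituted alkene carbons of a cyclobutenone made from dimethyl squarate. C6, C5 and C4a come from an (E)-3-oxoalkenyl arm on the ring sp3 carbon, and C4 is its ketone.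
- Ring A therefore arises by thermal four-electron ring opening to a dienylketene and six-electron closure (C4a–C8a bond), then tautomerization to the ortho-acyl phenol.
- The cyclobutenone precursor is assembled by Stille coupling (C5–C6 bond) of 4-chloro-2,3-dimethoxycyclobutenone with an (E)-β-stannyl enynone.
- The stannyl enynone comes from (E)-3-(tributylstannyl)propenal (from propargyl alcohol) and the ring B arylacetylene (from 3-hydroxy-4,5-dimethoxybenzaldehyde). Ring order: B (bought), A (step 10), C (step 11).

Key step: step 10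

Remark on the chemistry: chloride 12 is assumed to be too ionization-prone for chromatography and is made cold, under neutral conditions, and used crude at once. The stereocentres in 8, 11, 12, 13 and 15 are racemic and none survives into the achiral target.

**Route**

Step 1
Reactants: 1 3-hydroxy-4,5-dimethoxybenzaldehyde
Product: 2 3-(benzyloxy)-4,5-dimethoxybenzaldehyde
Conditions: BnBr, K2CO3, DMF, rt
Reagents that add atoms: benzyl bromide, BrCc1ccccc1
Why: Williamson etherification of the phenoxide with a benzylic bromide, which leaves the aldehyde untouched.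

Step 2
Reactants: 2 3-(benzyloxy)-4,5-dimethoxybenzaldehyde
Product: 3 1-(benzyloxy)-5-ethynyl-2,3-dimethoxybenzene
Conditions: dimethyl (1-diazo-2-oxopropyl)phosphonate, K2CO3, MeOH, 0 °C to rt
Reagents that add atoms: dimethyl (1-diazo-2-oxopropyl)phosphonate, CC(=O)C(=[N+]=[N-])P(=O)(OC)OC
Why: Ohira–Bestmann (Seyferth–Gilbert) homologation turns the aryl aldehyde into the terminal alkyne under mild carbonate/methanol conditions that do not affect the benzyl or methyl ethers.

Step 3
Reactants: 4 propargyl alcohol (prop-2-yn-1-ol)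
Product: 5 (2E)-3-(tributylstannyl)prop-2-en-1-ol
Conditions: Bu3SnH, AIBN (cat.), neat, 80 °C; chromatography
Reagents that add atoms: tributyltin hydride, CCCC[SnH](CCCC)CCCC
Why: Radical hydrostannylation of the terminal alkyne places tin at the terminus, and reversible stannyl-radical addition on heating should equilibrate the adduct toward the (E)-β-stannyl allylic alcohol, which is separated from minor Z and internal isomers.

Step 4
Reactants: 5 (2E)-3-(tributylstannyl)prop-2-en-1-ol
Product: 6 (2E)-3-(tributylstannyl)prop-2-enal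
Conditions: MnO2, CH2Cl2, rt
Reagents that add atoms: none
Why: Allylic alcohol oxidation with activated MnO2 is neutral, so the vinyl C–Sn bond and the E geometry are preserved.

Step 5
Reactants: 3 1-(benzyloxy)-5-ethynyl-2,3-dimethoxybenzene; 6 (2E)-3-(tributylstannyl)prop-2-enal
Product: 8 (1E)-5-[3-(benzyloxy)-4,5-dimethoxyphenyl]-1-(tributylstannyl)pent-1-en-4-yn-3-ol (racemic), via lithium acetylide 7 (not isolated)
Conditions: n-BuLi, THF, −78 °C; then 6, −78 °C; aq. NH4Cl
Reagents that add atoms: none
Why: 1,2-Addition of a lithium acetylide to the enal at low temperature, where an acetylide does not exchange with the vinylstannane; the carbinol centre forms racemic and is removed in step 6.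

Step 6
Reactants: 8 (1E)-5-[3-(benzyloxy)-4,5-dimethoxyphenyl]-1-(tributylstannyl)pent-1-en-4-yn-3-ol
Product: 9 (1E)-5-[3-(benzyloxy)-4,5-dimethoxyphenyl]-1-(tributylstannyl)pent-1-en-4-yn-3-one
Conditions: MnO2, CH2Cl2, rt
Reagents that add atoms: none
Why: The alcohol is both allylic and propargylic, so MnO2 oxidation should be fast and leaves the stannane, the alkyne and the E alkene intact.

Step 7
Reactants: 10 dimethyl squarate (3,4-dimethoxycyclobut-3-ene-1,2-dione)
Product: 11 4-hydroxy-2,3-dimethoxycyclobut-2-en-1-one (racemic)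
Conditions: LiAlH(OtBu)3, THF, −78 to 0 °C; cold aq. Rochelle salt (neutral work-up)
Reagents that add atoms: none
Why: Mono 1,2-reduction of a squarate ester by a bulky alkoxyaluminium hydride stops after one hydride because the product is a deactivated vinylogous ester, and the neutral work-up avoids the acid-promoted loss of methanol to the methoxycyclobutenedione; the C4 centre is racemic.

Step 8
Reactants: 11 4-hydroxy-2,3-dimethoxycyclobut-2-en-1-one
Product: 12 4-chloro-2,3-dimethoxycyclobut-2-en-1-one (racemic)
Conditions: 1-chloro-N,N,2-trimethylprop-1-en-1-amine, CH2Cl2, 0 °C; concentrated cold and used crude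
Reagents that add atoms: 1-chloro-N,N,2-trimethylprop-1-en-1-amine, CC(C)=C(Cl)N(C)C
Why: Deoxychlorination with an α-chloroenamine proceeds through an O-alkyl imidate salt that chloride displaces at C4 without any free acid, the neutral method used for other ionization-prone chlorides such as glycosyl chlorides.

Step 9
Reactants: 12 4-chloro-2,3-dimethoxycyclobut-2-en-1-one; 9 (1E)-5-[3-(benzyloxy)-4,5-dimethoxyphenyl]-1-(tributylstannyl)pent-1-en-4-yn-3-one
Product: 13 4-[(1E)-5-[3-(benzyloxy)-4,5-dimethoxyphenyl]-3-oxopent-1-en-4-yn-1-yl]-2,3-dimethoxycyclobut-2-en-1-one (racemic)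
Conditions: Pd2(dba)3 (cat.), AsPh3, THF, rt to 40 °C; rapid filtration through KF/silica, used at once
Reagents that add atoms: none
Why: Stille coupling, in which zerovalent palladium inserts into the allylic α-keto C–Cl bond, the vinylstannane transfers its alkenyl group with retention of E geometry and reductive elimination occurs at the less substituted C4, as established for 4-chlorocyclobutenones; AsPh3 speeds transmetalation without adding to the ynone, and the temperature stays below that of ring opening.

Step 10
Reactants: 13 4-[(1E)-5-[3-(benzyloxy)-4,5-dimethoxyphenyl]-3-oxopent-1-en-4-yn-1-yl]-2,3-dimethoxycyclobut-2-en-1-one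
Product: 16 3-[3-(benzyloxy)-4,5-dimethoxyphenyl]-1-(2-hydroxy-3,4-dimethoxyphenyl)prop-2-yn-1-one, via dienylketene 14 (not isolated), via cyclohexadienone 15 (not isolated)
Conditions: toluene (0.01 M), 100 °C, argon
Reagents that add atoms: none
Why: Heating cleaves the σ bond between the carbonyl carbon and the sp3 carbon of the four-membered ring in a conrotatory four-electron electrocyclic opening, giving a 2,3-dimethoxy dienylketene whose ketene carbon is the future C8a; the closest known reaction type is the thermal ring expansion of 4-alkenylcyclobutenones to phenols, a relative of the Moore rearrangement and the Danheiser benzannulation. Ring A is then closed by a disrotatory six-electron electrocyclization of 14 that joins the ketene carbon to the enone α-carbon (new C4a–C8a bond), and cyclohexa-2,4-dienone 15 enolizes irreversibly to the phenol, which is hydrogen-bonded to the ortho ynone carbonyl. The only stereocentre formed, C4a of 15, is erased by that tautomerization, so no stereocontrol is needed. The selectivity required is geometric: only the ketene in which the enone arm and the ketene lie on the same side of the newly formed C6=C7 double bond can close, and since the outward-rotated ketene can only revert to 13 when no trap is present, reversible opening should drain the material through 14. Regiochemistry needs no control, because the squarate core delivers the carbonyl and both methoxy carbons as the contiguous C8a–C8–C7 unit and the hydroxyl is necessarily ortho to the acyl group. Dilute, dry, base-free toluene is chosen to suppress ketene dimerization, nucleophilic capture and prototropic shift of the C4–H into conjugation with the enone.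

Step 11
Reactants: 16 3-[3-(benzyloxy)-4,5-dimethoxyphenyl]-1-(2-hydroxy-3,4-dimethoxyphenyl)prop-2-yn-1-one
Product: 18 2-[3-(benzyloxy)-4,5-dimethoxyphenyl]-7,8-dimethoxy-4H-chromen-4-one, via enaminone 17 (not isolated)
Conditions: Et2NH, EtOH, reflux
Reagents that add atoms: none
Why: Conjugate addition of the secondary amine to the ynone gives a β-amino enone whose β-carbon is attacked by the neighbouring phenol in a 6-endo addition–elimination that expels the amine, which avoids the 5-exo aurone pathway open to simple bases.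

Step 12
Reactants: 18 2-[3-(benzyloxy)-4,5-dimethoxyphenyl]-7,8-dimethoxy-4H-chromen-4-one
Product: 19 3'-hydroxy-4',5',7,8-tetramethoxyflavone [2-(3-hydroxy-4,5-dimethoxyphenyl)-7,8-dimethoxy-4H-chromen-4-one]
Conditions: H2 (1 atm), 10% Pd/C, EtOAc–EtOH, rt
Reagents that add atoms: none
Why: Hydrogenolysis of the benzyl aryl ether over palladium on carbon is much faster than reduction of the chromone C2=C3 bond, which is part of a vinylogous ester, so the reaction is stopped when 18 is consumed.

**Compound list**

1 | 3-hydroxy-4,5-dimethoxybenzaldehyde | COc1cc(C=O)cc(O)c1OC | starting material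
2 | 3-(benzyloxy)-4,5-dimethoxybenzaldehyde | COc1cc(C=O)cc(OCc2ccccc2)c1OC | intermediate
3 | 1-(benzyloxy)-5-ethynyl-2,3-dimethoxybenzene | C#Cc1cc(OC)c(OC)c(OCc2ccccc2)c1 | intermediate
4 | propargyl alcohol (prop-2-yn-1-ol) | C#CCO | starting material
5 | (2E)-3-(tributylstannyl)prop-2-en-1-ol | CCCC[Sn](CCCC)(CCCC)/C=C/CO | intermediate
6 | (2E)-3-(tributylstannyl)prop-2-enal | CCCC[Sn](CCCC)(CCCC)/C=C/C=O | intermediate
7 | lithium [3-(benzyloxy)-4,5-dimethoxyphenyl]ethynide (not isolated) | [Li]C#Cc1cc(OC)c(OC)c(OCc2ccccc2)c1 | intermediate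
8 | (1E)-5-[3-(benzyloxy)-4,5-dimethoxyphenyl]-1-(tributylstannyl)pent-1-en-4-yn-3-ol (racemic) | CCCC[Sn](CCCC)(CCCC)/C=C/C(O)C#Cc1cc(OC)c(OC)c(OCc2ccccc2)c1 | intermediate
9 | (1E)-5-[3-(benzyloxy)-4,5-dimethoxyphenyl]-1-(tributylstannyl)pent-1-en-4-yn-3-one | CCCC[Sn](CCCC)(CCCC)/C=C/C(=O)C#Cc1cc(OC)c(OC)c(OCc2ccccc2)c1 | intermediate
10 | dimethyl squarate (3,4-dimethoxycyclobut-3-ene-1,2-dione) | COC1=C(OC)C(=O)C1=O | starting material
11 | 4-hydroxy-2,3-dimethoxycyclobut-2-en-1-one (racemic) | COC1=C(OC)C(O)C1=O | intermediate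
12 | 4-chloro-2,3-dimethoxycyclobut-2-en-1-one (racemic) | COC1=C(OC)C(Cl)C1=O | intermediate
13 | 4-[(1E)-5-[3-(benzyloxy)-4,5-dimethoxyphenyl]-3-oxopent-1-en-4-yn-1-yl]-2,3-dimethoxycyclobut-2-en-1-one (racemic) | COC1=C(OC)C(/C=C/C(=O)C#Cc2cc(OC)c(OC)c(OCc3ccccc3)c2)C1=O | intermediate
14 | (3E,5E)-9-[3-(benzyloxy)-4,5-dimethoxyphenyl]-2,3-dimethoxynona-1,3,5-trien-8-yne-1,7-dione (dienylketene, ketene and enone arm cis across C3=C4; not isolated) | O=C=C(OC)/C(OC)=C\C=C\C(=O)C#Cc1cc(OC)c(OC)c(OCc2ccccc2)c1 | intermediate
15 | 6-{3-[3-(benzyloxy)-4,5-dimethoxyphenyl]prop-2-ynoyl}-2,3-dimethoxycyclohexa-2,4-dien-1-one (racemic; not isolated) | COC1=C(OC)C(=O)C(C(=O)C#Cc2cc(OC)c(OC)c(OCc3ccccc3)c2)C=C1 | intermediate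
16 | 3-[3-(benzyloxy)-4,5-dimethoxyphenyl]-1-(2-hydroxy-3,4-dimethoxyphenyl)prop-2-yn-1-one | COc1ccc(C(=O)C#Cc2cc(OC)c(OC)c(OCc3ccccc3)c2)c(O)c1OC | intermediate
17 | 3-[3-(benzyloxy)-4,5-dimethoxyphenyl]-3-(diethylamino)-1-(2-hydroxy-3,4-dimethoxyphenyl)prop-2-en-1-one (alkene geometry not fixed; not isolated) | CCN(CC)C(=CC(=O)c1ccc(OC)c(OC)c1O)c1cc(OC)c(OC)c(OCc2ccccc2)c1 | intermediate
18 | 2-[3-(benzyloxy)-4,5-dimethoxyphenyl]-7,8-dimethoxy-4H-chromen-4-one | COc1cc(-c2cc(=O)c3ccc(OC)c(OC)c3o2)cc(OCc2ccccc2)c1OC | intermediate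
19 | 3'-hydroxy-4',5',7,8-tetramethoxyflavone | COc1cc(-c2cc(=O)c3ccc(OC)c(OC)c3o2)cc(O)c1OC | target

**Step count**

Total steps: 12. Longest linear sequence: 8 steps (1 → 2 → 3 → 8 → 9 → 13 → 16 → 18 → 19; the branch from propargyl alcohol is equally long).

**Steps most likely to fail**

1. Step 10 (key step). The ketene may be consumed by dimerization or by stray nucleophiles before the closable isomer cyclizes. Alternatively the C4–H, which is γ to the enone, may shift so that the alkene moves into conjugation with the ring, and such a 4-alkylidenecyclobutenone cannot open productively. The fallback removes the acyl group from the alkenyl arm during the ring expansion and sets out from alcohol 8 and chloride 12. Silylation of 8 (TBSCl, imidazole, DMF) should give tert-butyl({(1E)-5-[3-(benzyloxy)-4,5-dimethoxyphenyl]-1-(tributylstannyl)pent-1-en-4-yn-3-yl}oxy)dimethylsilane F1. Stille coupling of F1 with 12 under the step 9 conditions should give 4-[(1E)-5-[3-(benzyloxy)-4,5-dimethoxyphenyl]-3-[(tert-butyldimethylsilyl)oxy]pent-1-en-4-yn-1-yl]-2,3-dimethoxycyclobut-2-en-1-one F2 as a diastereomer mixture. Heating F2 in toluene at 100 °C should then give 6-{3-[3-(benzyloxy)-4,5-dimethoxyphenyl]-1-[(tert-butyldimethylsilyl)oxy]prop-2-yn-1-yl}-2,3-dimethoxyphenol F3, the alkenyl case for which this ring expansion is best established. Desilylation (Bu4NF, AcOH, THF) should give 6-{3-[3-(benzyloxy)-4,5-dimethoxyphenyl]-1-hydroxyprop-2-yn-1-yl}-2,3-dimethoxyphenol F4, and MnO2 oxidation of its benzylic, propargylic alcohol returns the route to 16.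

2. Step 8. Ionization of the C4–Cl bond, followed by chloride attack on a methoxy methyl group or by hydrolysis during handling, would drain the material to the methoxycyclobutenedione. The fallback replaces the halide by a carboxylate leaving group and sets out from 11. Acetylation (Ac2O, pyridine, DMAP cat., CH2Cl2, 0 °C) should give 2,3-dimethoxy-4-oxocyclobut-2-en-1-yl acetate F5. Palladium-catalysed coupling of this allylic acetate with stannane 9 (Pd2(dba)3, LiCl, DMF, rt to 40 °C; the allylic acetate–vinylstannane coupling) comes back to the route at 13.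

3. Step 9. Transmetalation from the electron-poor β-stannyl enone may be slow, so that protodestannylation of 9 or decomposition of 12 outruns the coupling. The fallback gives up the squarate construction of ring A and sets out from aldehyde 2. Claisen–Schmidt condensation of 2 with purchased 1-(2-hydroxy-3,4-dimethoxyphenyl)ethan-1-one F6 (KOH, EtOH, rt) should give (2E)-3-[3-(benzyloxy)-4,5-dimethoxyphenyl]-1-(2-hydroxy-3,4-dimethoxyphenyl)prop-2-en-1-one F7. Oxidative cyclization of this 2'-hydroxychalcone (I2 cat., DMSO, 130 °C) comes back to the route at 18.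

**Further compounds**

F1 | step 10 | tert-butyl({(1E)-5-[3-(benzyloxy)-4,5-dimethoxyphenyl]-1-(tributylstannyl)pent-1-en-4-yn-3-yl}oxy)dimethylsilane (racemic) | CCCC[Sn](CCCC)(CCCC)/C=C/C(O[Si](C)(C)C(C)(C)C)C#Cc1cc(OC)c(OC)c(OCc2ccccc2)c1
F2 | step 10 | 4-[(1E)-5-[3-(benzyloxy)-4,5-dimethoxyphenyl]-3-[(tert-butyldimethylsilyl)oxy]pent-1-en-4-yn-1-yl]-2,3-dimethoxycyclobut-2-en-1-one (diastereomer mixture) | COC1=C(OC)C(/C=C/C(O[Si](C)(C)C(C)(C)C)C#Cc2cc(OC)c(OC)c(OCc3ccccc3)c2)C1=O
F3 | step 10 | 6-{3-[3-(benzyloxy)-4,5-dimethoxyphenyl]-1-[(tert-butyldimethylsilyl)oxy]prop-2-yn-1-yl}-2,3-dimethoxyphenol (racemic) | COc1ccc(C(O[Si](C)(C)C(C)(C)C)C#Cc2cc(OC)c(OC)c(OCc3ccccc3)c2)c(O)c1OC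
F4 | step 10 | 6-{3-[3-(benzyloxy)-4,5-dimethoxyphenyl]-1-hydroxyprop-2-yn-1-yl}-2,3-dimethoxyphenol (racemic) | COc1ccc(C(O)C#Cc2cc(OC)c(OC)c(OCc3ccccc3)c2)c(O)c1OC
F5 | step 8 | 2,3-dimethoxy-4-oxocyclobut-2-en-1-yl acetate (racemic) | COC1=C(OC)C(OC(C)=O)C1=O
F6 | step 9 | 1-(2-hydroxy-3,4-dimethoxyphenyl)ethan-1-one (purchased) | CC(=O)c1ccc(OC)c(OC)c1O
F7 | step 9 | (2E)-3-[3-(benzyloxy)-4,5-dimethoxyphenyl]-1-(2-hydroxy-3,4-dimethoxyphenyl)prop-2-en-1-one | COc1ccc(C(=O)/C=C/c2cc(OC)c(OC)c(OCc3ccccc3)c2)c(O)c1OC
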